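The ratio I watch in the west flask is the rate at which nucleophile takes electrophile over the rate at which it takes protic impurity. If both steps are first order in each partner, free nucleophile cancels from this ratio, however much is bound. With the impurity nearly constant, the logarithm of electrophile charged over electrophile left equals a constant times quenched nucleophile over impurity.

all flasks: electrophile 0.13 M

| flask | nucleophile | free base | protic impurity | remark | time |
|---|---|---|---|---|---|
| west | 0.80 equiv | 1.2 equiv | 0.13 M | the very flask that is asked about, followed so far |  |
| south-west | 0.80 equiv | 1.2 equiv | 0.26 M | run made earlier |  |
| flask | 0.800 equiv | 1.20 equiv | 0.130 M |  | 6.0 h |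

- west (time / h: electrophile / %, target / %): 0.200: 64.3, 33.6; 0.667: 50.6, 46.6; 1.00: 42.8, 50.4; 1.50: 37.8, 53.4; 2.50: 31.4, 51.6
- south-west (time / h: electrophile / %, target / %): 0.200: 66.1, 32.5; 0.333: 59.7, 37.4; 0.667: 51.4, 44.9; 1.33: 41.4, 50.3; 2.50: 35.2, 48.1

(scatter of a reading: 0.5 percentage points)

- part of the electrophile that has reacted at 6.0 h
- share of the unused nucleophile that is free and not bound as protonated nucleophile, at 6.0 h

- the earlier runs do not show how much of nucleophile is bound; that part of a forecast is a guess

I read the last rows against each other. With twice the impurity, the south-west run has 35.2% electrophile left, against 31.4% in the west run, so I suppose the impurity consumes nucleophile. I assume the south-west row is that run's end, with its nucleophile used up. Then 15.2% of the electrophile charge, as nucleophile, went to impurity. This gives the selectivity factor, the first rate constant over the second, as 13.7.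

For the west flask, electrophile left equals what the nucleophile charge cannot reach plus the quenched part. Two rounds from the last west reading, 28.4% and then 29.2%, leave me at 70.8% reacted. The bound share I cannot read.

The forecast says 75% reacted, which differs from my figure, and 30% free, the latter “very uncertain”.

    electrophile + nucleophile → acid set free + target (k = 0.785 M⁻¹ min⁻¹)
    nucleophile + acid set free ⇌ protonated nucleophile, settled at all times (K = 458 M⁻¹)
    acid set free + free base ⇌ salt of the base (K = 45200 M⁻¹, k = 1.59 M⁻¹ min⁻¹)
    target ⇌ isomer of the product (K = 2.95, k = 0.00258 min⁻¹)
    nucleophile + protic impurity → quenched reagent (k = 0.0548 M⁻¹ min⁻¹)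

The flask gives 71.6% reacted and 98.4% free, and its 28.4% electrophile left stands beside the 29.2% from factor 13.7. At 0.600 h the flask's free nucleophile, the limiting reagent, stood at 9.71% of its charge, which was 28.9% of the unused nucleophile, and at 3.00 h the free part stood at 1.34% of the charge. By 6.00 h electrophile was 28.4% while target had fallen to 35.7% and the isomer of the product had risen to 35.8%, a conversion that leaves the reacted part unchanged.

For the neighbour flask with 0.052 M impurity, factor 13.7 gives 24.7% and then 24.1% left, so 75.9% reacted. That flask computes to 76.2%.

(The numbers in the tables were generated by integration with constants of no real substance; noise was put on by code.)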